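**Strategy.** The route rests on cutting ring C of the isoflavan at C3–C4 and O1–C2. Ring A then provides an ortho-quinone methide (O1, C8a, C4a, C4) and ring B a two-carbon arylacetyl unit (C2, C3). A chiral carbene-bound enolate adds through C3 to the methide carbon C4, and the rearomatised phenoxide O1 acylates C2, so one operation closes the lactone ring and sets C3, the only stereocentre. The precursors are a silyl-masked 2-(chloromethyl)phenol bearing the 7-benzyloxy and 8-methoxy groups and the N-acyl imidazole of (2,3,4,5-tetramethoxyphenyl)acetic acid. The lactone carbonyl is afterwards removed by reduction and Mitsunobu ring closure.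

Key step: step 10

Assumption: the (5aS,10bR) antipode of the aminoindanol-derived N-mesityl triazolium salt is taken to expose the Si face of the enolate carbon; this sense of induction is not established for this substrate and is to be verified on the first run, the (5aR,10bS) salt being used otherwise with no other change.

Design choices:
- The benzylic leaving group is chloride, not bromide. A para-benzyloxy and an ortho-silyloxy donor would make the bromide too easily ionised to isolate and a better alkylating agent for the carbene and for imidazole.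
- O7 stays a benzyl ether because it is inert to fluoride, so no para-quinone methide can form.
- The lactone is taken to the chroman through the diol, because a free lactol would open to an epimerisable α-aryl aldehyde.

**Step 1**
Reactants: 1 2-methoxybenzene-1,3-diol (2-methoxyresorcinol)
Product: 2 2,4-dihydroxy-3-methoxybenzaldehyde
Conditions: POCl3, DMF, MeCN, −15 °C to rt; then H2O, 50 °C
Reagents that add atoms: N,N-dimethylformamide, CN(C)C=O; water, O
Why: Vilsmeier–Haack formylation, in which both hydroxyl groups direct the chloroiminium ion to C4 (ortho to one, para to the other) and the symmetry of 1 makes C4 and C6 identical, so one aldehyde should result after hydrolysis of the iminium salt.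

**Step 2**
Reactants: 2 2,4-dihydroxy-3-methoxybenzaldehyde
Product: 3 4-(benzyloxy)-2-hydroxy-3-methoxybenzaldehyde
Conditions: BnBr (1.05 equiv), NaHCO3, KI (cat.), MeCN, 70 °C
Reagents that add atoms: benzyl bromide, BrCc1ccccc1
Why: Williamson etherification under a weak base, in which only the 4-OH (para to the formyl group, more acidic, not chelated) is ionised while the 2-OH stays hydrogen-bonded to the carbonyl, so benzylation should occur at O4 alone.

**Step 3**
Reactants: 3 4-(benzyloxy)-2-hydroxy-3-methoxybenzaldehyde
Product: 4 4-(benzyloxy)-2-[(tert-butyldimethylsilyl)oxy]-3-methoxybenzaldehyde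
Conditions: TBSCl, imidazole, DMF, rt; neutral work-up
Reagents that add atoms: tert-butyldimethylsilyl chloride, CC(C)(C)[Si](C)(C)Cl
Why: Imidazole-promoted silylation of the chelated phenol installs the fluoride-labile trigger on the oxygen that becomes O1, and the benzyl ether is unaffected.

**Step 4**
Reactants: 4 4-(benzyloxy)-2-[(tert-butyldimethylsilyl)oxy]-3-methoxybenzaldehyde
Product: 5 {4-(benzyloxy)-2-[(tert-butyldimethylsilyl)oxy]-3-methoxyphenyl}methanol
Conditions: i-Bu2AlH, CH2Cl2, −78 °C; aq. potassium sodium tartrate
Reagents that add atoms: none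
Why: Hydride reduction of the aldehyde, in which the covalent aluminium alkoxide at −78 °C should not trigger the phenol-to-benzylic oxygen silyl shift that a free alkoxide (as with NaBH4 in methanol) can cause.

**Step 5**
Reactants: 5 {4-(benzyloxy)-2-[(tert-butyldimethylsilyl)oxy]-3-methoxyphenyl}methanol
Product: 7 tert-butyl[3-(benzyloxy)-6-(chloromethyl)-2-methoxyphenoxy]dimethylsilane, via benzylic mesylate 6 (not isolated)
Conditions: MsCl, i-Pr2NEt, CH2Cl2, 0 °C to rt; aqueous wash, filtration through neutral alumina, used within a day
Reagents that add atoms: methanesulfonyl chloride, CS(=O)(=O)Cl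
Why: Sulfonylation followed by in situ nucleophilic displacement of the electron-rich benzylic mesylate by the chloride of the ammonium salt, with a hindered amine that does not quaternise and water-soluble by-products, so the halide should be obtained without chromatography on silica.

**Step 6**
Reactants: 8 1,2,3,4-tetramethoxybenzene
Product: 9 1-bromo-2,3,4,5-tetramethoxybenzene
Conditions: NBS (1.0 equiv), MeCN, 0 °C to rt
Reagents that add atoms: N-bromosuccinimide, O=C1CCC(=O)N1Br
Why: Electrophilic aromatic bromination, in which the two free ring positions are equivalent and one equivalent of reagent should stop at the monobromide.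

**Step 7**
Reactants: 9 1-bromo-2,3,4,5-tetramethoxybenzene; 10 diethyl malonate
Product: 11 diethyl 2-(2,3,4,5-tetramethoxyphenyl)propanedioate
Conditions: bis(dibenzylideneacetone)palladium Pd(dba)2 (2 mol%), P(t-Bu)3·HBF4 (4 mol%), K3PO4, toluene, 80 °C
Reagents that add atoms: none
Why: Palladium-catalysed α-arylation of a malonate, in which the bulky electron-rich phosphine allows oxidative addition of the electron-rich ortho-substituted aryl bromide to zerovalent palladium and reductive elimination of the aryl–malonate bond.

**Step 8**
Reactants: 11 diethyl 2-(2,3,4,5-tetramethoxyphenyl)propanedioate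
Product: 13 (2,3,4,5-tetramethoxyphenyl)acetic acid, via arylmalonic acid 12 (not isolated)
Conditions: NaOH, EtOH/H2O, reflux; then aq. HCl to pH 1, 90 °C
Reagents that add atoms: sodium hydroxide, [Na+].[OH-]
Why: Saponification of both esters followed by thermal decarboxylation of the arylmalonic acid through a cyclic six-membered transition state (malonic ester synthesis).

**Step 9**
Reactants: 13 (2,3,4,5-tetramethoxyphenyl)acetic acid
Product: 14 1-(1H-imidazol-1-yl)-2-(2,3,4,5-tetramethoxyphenyl)ethan-1-one
Conditions: 1,1'-carbonyldiimidazole (1.1 equiv), CH2Cl2, rt; quick cold-water wash, crystallisation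
Reagents that add atoms: 1,1'-carbonyldiimidazole, O=C(n1ccnc1)n1ccnc1
Why: Carboxylic acid activation with carbonyldiimidazole, driven by loss of carbon dioxide, gives the isolable N-acyl imidazole that the carbene can later acylate itself with.

**Step 10**
Reactants: 7 tert-butyl[3-(benzyloxy)-6-(chloromethyl)-2-methoxyphenoxy]dimethylsilane; 14 1-(1H-imidazol-1-yl)-2-(2,3,4,5-tetramethoxyphenyl)ethan-1-one (1.5 equiv)
Product: 16 (3S)-7-(benzyloxy)-8-methoxy-3-(2,3,4,5-tetramethoxyphenyl)-3,4-dihydro-2H-chromen-2-one, via ortho-quinone methide 15 (not isolated)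
Conditions: (5aS,10bR)-2-(2,4,6-trimethylphenyl)-5a,10b-dihydro-4H,6H-indeno[2,1-b][1,2,4]triazolo[4,3-d][1,4]oxazin-2-ium tetrafluoroborate (15 mol%), CsF (2.5 equiv), 18-crown-6 (1.0 equiv), 4 Å MS, THF, −20 °C, 7 added over 2 h; cold filtration through a short silica pad, product used at once
Reagents that add atoms: none
Why: Fluoride cleaves the Si–O bond of 7 and the phenoxide expels chloride to give methide 15, while the free triazolylidene is acylated by 14 and loses the α-proton to give an azolium enolate; conjugate addition of the enolate carbon to the methide CH2 forms C3–C4 and rearomatises ring A, and the phenoxide then attacks the acyl azolium to form O1–C2 and release the carbene. The closest known reaction type is the carbene-catalysed formal (4+2) annulation of azolium enolates from acyl imidazoles with fluoride-generated ortho-quinone methides, which gives 3-substituted dihydrocoumarins. The single ring formed, the lactone (O1, C2, C3, C4, C4a, C8a), is closed by a 6-exo-trig acyl substitution after the intermolecular C–C bond has been made. C3 is set in the C–C bond-forming event, where the indane wall of the triazolium should shield one face of the Z-enolate so that the methide adds to the Si face of C3 (priorities C2 > aryl > H), which corresponds to 3S. Regiochemistry needs no control because 15 has one electrophilic terminus, the other ortho position carrying OMe and O7 being a fluoride-stable benzyl ether, and C-alkylation over O-alkylation is favoured by the soft methide terminus and the gain of aromaticity. The acidic C3–H of 16 is protected by the electron-rich ortho-methoxylated ring B, the low temperature, the weak base and immediate reduction.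

**Step 11**
Reactants: 16 (3S)-7-(benzyloxy)-8-methoxy-3-(2,3,4,5-tetramethoxyphenyl)-3,4-dihydro-2H-chromen-2-one
Product: 17 3-(benzyloxy)-6-[(2S)-3-hydroxy-2-(2,3,4,5-tetramethoxyphenyl)propyl]-2-methoxyphenol
Conditions: LiAlH4 (2.5 equiv), THF, −40 to 0 °C, lactone added to the hydride; aq. potassium sodium tartrate, pH 5–6
Reagents that add atoms: none
Why: Hydride reduction of the activated aryl ester to the phenol and primary alcohol, in which carbonyl addition at low temperature should outrun deprotonation at C3 and the transient aldehyde is reduced at once, after which the stereocentre is no longer acidic.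

**Step 12**
Reactants: 17 3-(benzyloxy)-6-[(2S)-3-hydroxy-2-(2,3,4,5-tetramethoxyphenyl)propyl]-2-methoxyphenol
Product: 18 (3S)-7-(benzyloxy)-8-methoxy-3-(2,3,4,5-tetramethoxyphenyl)-3,4-dihydro-2H-chromene
Conditions: PPh3, diisopropyl azodicarboxylate, THF (0.05 M), 0 °C to rt
Reagents that add atoms: none
Why: Intramolecular Mitsunobu etherification (6-exo-tet) of the only free phenol onto the activated primary alcohol, which does not touch the stereocentre.

**Step 13**
Reactants: 18 (3S)-7-(benzyloxy)-8-methoxy-3-(2,3,4,5-tetramethoxyphenyl)-3,4-dihydro-2H-chromene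
Product: 19 (3S)-8-methoxy-3-(2,3,4,5-tetramethoxyphenyl)-3,4-dihydro-2H-chromen-7-ol
Conditions: H2 (1 atm), 10% palladium on carbon (Pd/C), EtOAc/EtOH, rt
Reagents that add atoms: none
Why: Catalytic hydrogenolysis of the benzyl aryl ether, which should leave the methyl ethers and the chroman ring (no benzylic C–O bond) intact.

**Compound list**
1 | 2-methoxybenzene-1,3-diol (2-methoxyresorcinol) | COc1c(O)cccc1O | starting material
2 | 2,4-dihydroxy-3-methoxybenzaldehyde | COc1c(O)ccc(C=O)c1O | intermediate
3 | 4-(benzyloxy)-2-hydroxy-3-methoxybenzaldehyde | COc1c(OCc2ccccc2)ccc(C=O)c1O | intermediate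
4 | 4-(benzyloxy)-2-[(tert-butyldimethylsilyl)oxy]-3-methoxybenzaldehyde | COc1c(OCc2ccccc2)ccc(C=O)c1O[Si](C)(C)C(C)(C)C | intermediate
5 | {4-(benzyloxy)-2-[(tert-butyldimethylsilyl)oxy]-3-methoxyphenyl}methanol | COc1c(OCc2ccccc2)ccc(CO)c1O[Si](C)(C)C(C)(C)C | intermediate
6 | 4-(benzyloxy)-2-[(tert-butyldimethylsilyl)oxy]-3-methoxybenzyl methanesulfonate | COc1c(OCc2ccccc2)ccc(COS(C)(=O)=O)c1O[Si](C)(C)C(C)(C)C | intermediate (not isolated)
7 | tert-butyl[3-(benzyloxy)-6-(chloromethyl)-2-methoxyphenoxy]dimethylsilane | COc1c(OCc2ccccc2)ccc(CCl)c1O[Si](C)(C)C(C)(C)C | intermediate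
8 | 1,2,3,4-tetramethoxybenzene | COc1ccc(OC)c(OC)c1OC | starting material
9 | 1-bromo-2,3,4,5-tetramethoxybenzene | COc1cc(Br)c(OC)c(OC)c1OC | intermediate
10 | diethyl malonate (diethyl propanedioate) | CCOC(=O)CC(=O)OCC | starting material
11 | diethyl 2-(2,3,4,5-tetramethoxyphenyl)propanedioate | CCOC(=O)C(C(=O)OCC)c1cc(OC)c(OC)c(OC)c1OC | intermediate
12 | 2-(2,3,4,5-tetramethoxyphenyl)propanedioic acid | COc1cc(C(C(=O)O)C(=O)O)c(OC)c(OC)c1OC | intermediate (not isolated)
13 | (2,3,4,5-tetramethoxyphenyl)acetic acid | COc1cc(CC(=O)O)c(OC)c(OC)c1OC | intermediate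
14 | 1-(1H-imidazol-1-yl)-2-(2,3,4,5-tetramethoxyphenyl)ethan-1-one | O=C(Cc1cc(OC)c(OC)c(OC)c1OC)n1ccnc1 | intermediate
15 | 3-(benzyloxy)-2-methoxy-6-methylidenecyclohexa-2,4-dien-1-one | C=C1C=CC(OCc2ccccc2)=C(OC)C1=O | intermediate (not isolated)
16 | (3S)-7-(benzyloxy)-8-methoxy-3-(2,3,4,5-tetramethoxyphenyl)-3,4-dihydro-2H-chromen-2-one | COc1cc([C@H]2C(=O)Oc3c(ccc(OCc4ccccc4)c3OC)C2)c(OC)c(OC)c1OC | intermediate
17 | 3-(benzyloxy)-6-[(2S)-3-hydroxy-2-(2,3,4,5-tetramethoxyphenyl)propyl]-2-methoxyphenol | COc1cc([C@H](Cc2ccc(OCc3ccccc3)c(OC)c2O)CO)c(OC)c(OC)c1OC | intermediate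
18 | (3S)-7-(benzyloxy)-8-methoxy-3-(2,3,4,5-tetramethoxyphenyl)-3,4-dihydro-2H-chromene | COc1cc([C@H]2COc3c(ccc(OCc4ccccc4)c3OC)C2)c(OC)c(OC)c1OC | intermediate
19 | (3S)-8-methoxy-3-(2,3,4,5-tetramethoxyphenyl)-3,4-dihydro-2H-chromen-7-ol | COc1cc([C@H]2COc3c(ccc(O)c3OC)C2)c(OC)c(OC)c1OC | target

**Totals**
Total step count: 13.
Longest linear sequence: 9 steps (steps 1–5, then 10–13, from 2-methoxyresorcinol).

**Steps most likely to fail**

Step 10. The facial selectivity of the enolate addition may be poor or of the wrong sense. The configuration at C3 may erode in the basic fluoride medium. The methide may be consumed by imidazole or by self-condensation before the enolate reaches it. The fallback is auxiliary-controlled alkylation; it sets out from acid 13 and chloride 7 and comes back at diol 17. Acid 13 is converted through its pivaloyl mixed anhydride (pivaloyl chloride, Et3N, then the lithium salt of (4S)-4-benzyl-1,3-oxazolidin-2-one) into the imide (4S)-4-benzyl-3-[(2,3,4,5-tetramethoxyphenyl)acetyl]-1,3-oxazolidin-2-one F1. Its sodium Z-enolate (NaN(SiMe3)2, THF, −78 °C) is alkylated with 7 in the presence of NaI (Evans asymmetric alkylation), the benzyl group of the auxiliary directing the electrophile to the face that gives 2S, to give (4S)-4-benzyl-3-[(2S)-3-{4-(benzyloxy)-2-[(tert-butyldimethylsilyl)oxy]-3-methoxyphenyl}-2-(2,3,4,5-tetramethoxyphenyl)propanoyl]-1,3-oxazolidin-2-one F2. Reductive removal of the auxiliary with LiBH4 in wet THF at 0 °C should give (2S)-3-{4-(benzyloxy)-2-[(tert-butyldimethylsilyl)oxy]-3-methoxyphenyl}-2-(2,3,4,5-tetramethoxyphenyl)propan-1-ol F3. Bu4NF buffered with AcOH then removes the silyl group to give 17.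

Step 5. The very electron-rich benzylic chloride may ionise and alkylate itself on isolation, or the aryl silyl ether may be lost during mesylation. The fallback is a silicon-free and halide-free methide precursor released by base; it sets out from aldehyde 3 and comes back at lactone 16. NaBH4 in MeOH/THF at 0 °C reduces 3 to 3-(benzyloxy)-6-(hydroxymethyl)-2-methoxyphenol F4. Sodium 4-methylbenzenesulfinate in aqueous formic acid at rt replaces the benzylic hydroxyl (acid-promoted loss of water, capture of the benzylic cation by sulfinate) to give the crystalline sulfone 3-(benzyloxy)-2-methoxy-6-[(4-methylbenzenesulfonyl)methyl]phenol F5. With the triazolium salt of step 10 and Cs2CO3 in place of CsF, F5 loses sulfinate to give the same methide 15, which the azolium enolate from 14 should convert into 16.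

Step 11. The configuration at C3 may erode by enolisation of the aryl lactone, or of the transient α-aryl aldehyde, under the basic hydride before reduction is complete. The fallback is reductive deoxygenation under Lewis-acidic conditions in place of diol formation and Mitsunobu closure; it sets out from 16 and comes back at chroman 18. i-Bu2AlH in CH2Cl2 at −78 °C gives (3S)-7-(benzyloxy)-8-methoxy-3-(2,3,4,5-tetramethoxyphenyl)-3,4-dihydro-2H-chromen-2-ol F6 as its aluminium derivative. Without release of the free lactol, Et3SiH and BF3·OEt2 are added at −78 °C and the mixture is warmed to −20 °C, so that the aryloxocarbenium ion is reduced by the silane to 18.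

**Further compounds**
F1 | step 10 | (4S)-4-benzyl-3-[(2,3,4,5-tetramethoxyphenyl)acetyl]-1,3-oxazolidin-2-one | COc1cc(CC(=O)N2[C@@H](Cc3ccccc3)COC2=O)c(OC)c(OC)c1OC
F2 | step 10 | (4S)-4-benzyl-3-[(2S)-3-{4-(benzyloxy)-2-[(tert-butyldimethylsilyl)oxy]-3-methoxyphenyl}-2-(2,3,4,5-tetramethoxyphenyl)propanoyl]-1,3-oxazolidin-2-one | COc1cc([C@H](Cc2ccc(OCc3ccccc3)c(OC)c2O[Si](C)(C)C(C)(C)C)C(=O)N2[C@@H](Cc3ccccc3)COC2=O)c(OC)c(OC)c1OC
F3 | step 10 | (2S)-3-{4-(benzyloxy)-2-[(tert-butyldimethylsilyl)oxy]-3-methoxyphenyl}-2-(2,3,4,5-tetramethoxyphenyl)propan-1-ol | COc1cc([C@H](Cc2ccc(OCc3ccccc3)c(OC)c2O[Si](C)(C)C(C)(C)C)CO)c(OC)c(OC)c1OC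
F4 | step 5 | 3-(benzyloxy)-6-(hydroxymethyl)-2-methoxyphenol | COc1c(OCc2ccccc2)ccc(CO)c1O
F5 | step 5 | 3-(benzyloxy)-2-methoxy-6-[(4-methylbenzenesulfonyl)methyl]phenol | COc1c(OCc2ccccc2)ccc(CS(=O)(=O)c2ccc(C)cc2)c1O
F6 | step 11 | (3S)-7-(benzyloxy)-8-methoxy-3-(2,3,4,5-tetramethoxyphenyl)-3,4-dihydro-2H-chromen-2-ol (both C2 epimers) | COc1cc([C@H]2C(O)Oc3c(ccc(OCc4ccccc4)c3OC)C2)c(OC)c(OC)c1OC
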